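Late in the amber run the complex with two exchanged reads 9.6 % at 20.0 h and 10.0 % at 25.0 h, with 3.3 % of the complex with three exchanged beside it, so the third exchange is already drawing on it.

| setting | red | amber | flask |
|---|---|---|---|
| starting complex | 21 mM | 21 mM | 21 mM |
| incoming ligand | 10 mM | 16 mM | 21.0 mM |
| remark | run made earlier | run made earlier |  |
| time |  |  | 20 h |

| run | time / h | complex with two exchanged / % | complex with three exchanged / % |
|---|---|---|---|
| red | 2.00 | 0.1 | 0 |
| red | 4.00 | 3.4 | 1.7 |
| red | 10.0 | 2.2 | 0.3 |
| red | 25.0 | 5.0 | 0 |
| amber | 6.00 | 3.6 | 1.5 |
| amber | 12.0 | 7.3 | 2.3 |
| amber | 20.0 | 9.6 | 2.2 |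
| amber | 25.0 | 10.0 | 3.3 |

(each reading ± 1 percentage point)

- equivalents of incoming ligand to starting complex, everything else as given, that leave most complex with two exchanged at 20 h
- the amount of complex with two exchanged then, in percent of the starting complex charged
- the amount of complex with two exchanged with the amounts as given

- the earlier runs were read with a standard deviation of 1 percentage point
- steps thought possible: starting complex + incoming ligand <-> leaving ligand + complex with one exchanged; complex with one exchanged + incoming ligand <-> leaving ligand + complex with two exchanged; complex with two exchanged + incoming ligand <-> leaving ligand + complex with three exchanged; leaving ligand + starting complex -> side product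

Summing the amber readings of the complex with two exchanged over time gives 1.60 h of full charge. Dividing the last three-exchanged reading by that gives a pseudo-first-order loss of 0.0206 h⁻¹, a reading that carries the scatter of 1 percentage point. Per mM of the amber charge this is 0.00129 mM⁻¹ h⁻¹.

Let N be the number of lifetimes a two-exchanged complex spends against the third exchange: loss constant times free incoming ligand times time. In a chain of two like steps the middle species peaks at N of one. That needs 38.8 mM free at 20 h, and about one ligand taken up per starting complex makes a charge of 59.8 mM.

The weak link is the charge, which is not the free ligand. The last amber readings hold 6.28 mM of ligand in the two products, which leaves at most 9.72 mM free. The loss constant per mM of free ligand therefore rises to 0.00212 mM⁻¹ h⁻¹. N of one then needs 23.6 mM free, and the charge to commit to is 44.6 mM.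

The forecast puts the best at 2.2 equiv with 42 %, and 16 % at the charges given, “though this is a long extrapolation”.

The simulation gives 12.4 % at the charges given, and the best at 4.20 equiv with 19.9 %.

    starting complex + incoming ligand ⇌ leaving ligand + complex with one exchanged (K = 0.635, k = 0.00582 M⁻¹ s⁻¹)
    complex with one exchanged + incoming ligand ⇌ leaving ligand + complex with two exchanged (K = 1.20, k = 0.00122 M⁻¹ s⁻¹)
    complex with two exchanged + incoming ligand ⇌ leaving ligand + complex with three exchanged (K = 1.50, k = 0.00113 M⁻¹ s⁻¹)
    leaving ligand + starting complex → side product (k = 3.76 × 10⁻⁴ M⁻¹ s⁻¹)

In the flask, free incoming ligand at 20.0 h is 7.80 mM, so N, reckoned with the loss constant as read from the amber run and carrying its scatter, is 0.331. The wearing away of incoming ligand and the return of leaving ligand with the complex with two exchanged together hold that complex down: it stands at 18.2 % without the first and 16.3 % without the second. The neighbour flask charged with 53 mM keeps 25.9 mM free, so its N, reckoned with the same amber reading, is 1.10. It holds 18.9 % of the complex with two exchanged beside 25.0 % of the complex with three exchanged, 1.0 point below the best.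

The readings stem from a simulated flask on assumed constants.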